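The oxolane ring (O1, C2 aryl, C3 with the acyloxymethyl arm, C4 arylmethyl, C5) is disconnected at C4–C5 and at O1–C2. The route exploits that C5 is a single oxygenated methylene attached only to C4, while the C3 arm, as a free CH2OH, is homoallylic to a C4=CH–aryl styrene: C5 is brought in as carbon monoxide. A hydroxyl-directed hydroformylation of an open-chain (E)-4-aryl-2-[aryl(silyloxy)methyl]but-3-en-1-ol, available by an Evans syn aldol, should form the C4–C5 bond, set C4 and close a temporary five-membered lactol in one operation. Lactol reduction, acid-induced O1–C2 closure, esterification and debenzylation complete the synthesis.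

Key step: step 6

Remark on the chemistry: the labels O1 and C2 to C5 of the target oxolane are used for the same atoms in every open-chain compound; Ar = 4-benzyloxy-3-methoxyphenyl and TBS = tert-butyldimethylsilyl. The C2 configuration made in step 3 is not relied upon, because C2 is re-formed in step 8. (R)-2-Methylbutanoic acid is taken as a commercial single enantiomer. The precursor keeps a TBS ether on the C2 oxygen (it blocks a second homoallylic directing hydroxyl and later serves as the leaving group) and benzyl ethers on both phenols.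

Step 1
Reactants: 1 4-benzyloxy-3-methoxybenzaldehyde; 2 (2-carboxyethyl)triphenylphosphonium bromide
Product: 4 (E)-4-(4-benzyloxy-3-methoxyphenyl)but-3-enoic acid, via phosphonium ylide 3 (not isolated)
Conditions: 2, NaN(SiMe3)2 (2.1 equiv), THF, 0 °C; then 1, 0 °C to rt; aq. HCl work-up
Reagents that add atoms: none
Why: Wittig reaction: double deprotonation of 2 gives the carboxylate ylide 3, which adds to the aryl aldehyde and collapses to the β,γ-unsaturated acid, the (E) alkene being the isomer this salt is known to favour with aromatic aldehydes; no stereocenter is formed.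

Step 2
Reactants: 4 (E)-4-Ar-but-3-enoic acid; 5 (R)-4-benzyloxazolidin-2-one
Product: 7 (R)-4-benzyl-3-[(E)-4-Ar-but-3-enoyl]oxazolidin-2-one, via mixed pivalic anhydride 6 (not isolated)
Conditions: t-BuCOCl, Et3N, THF, −20 °C; then LiCl, 5, −20 °C to rt
Reagents that add atoms: none
Why: N-Acylation of the oxazolidinone through mixed anhydride 6, with LiCl and Et3N activating the auxiliary, is mild, occurs at the less hindered carbonyl and gives the aryl-conjugated alkene no reason to migrate; the auxiliary stereocenter is untouched.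

Step 3
Reactants: 7 (R)-4-benzyl-3-[(E)-4-Ar-but-3-enoyl]oxazolidin-2-one; 1 4-benzyloxy-3-methoxybenzaldehyde
Product: 9 syn aldol adduct (R)-4-benzyl-3-[(2R,3E)-4-Ar-2-[(R)-Ar(hydroxy)methyl]but-3-enoyl]oxazolidin-2-one, via dibutylboron dienolate 8 (not isolated)
Conditions: Bu2BOTf (1.2 equiv), i-Pr2NEt (1.4 equiv), CH2Cl2, −78 to 0 °C; then 1, −78 to 0 °C; pH 7 buffer, MeOH, H2O2, 0 °C
Reagents that add atoms: none
Why: Evans syn aldol: soft enolisation with Bu2BOTf gives the (Z)-boron dienolate 8, which should react at its α-carbon through a closed chair-like transition state on the face away from the benzyl group of the (R)-auxiliary, so that C3 (2R in the imide) and the syn carbinol C2 (R) are set together by the auxiliary.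

Step 4
Reactants: 9 syn aldol adduct
Product: 10 (R)-4-benzyl-3-[(2R,3E)-4-Ar-2-[(R)-Ar(OTBS)methyl]but-3-enoyl]oxazolidin-2-one
Conditions: TBSOTf, 2,6-lutidine, CH2Cl2, −78 to 0 °C
Reagents that add atoms: tert-butyldimethylsilyl trifluoromethanesulfonate (TBSOTf), CC(C)(C)[Si](C)(C)OS(=O)(=O)C(F)(F)F
Why: Silylation of a hindered secondary benzylic alcohol with a silyl triflate and 2,6-lutidine is fast at low temperature, forms no stereocenter and masks the C2 oxygen, which would otherwise act as a second homoallylic directing group in step 6.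

Step 5
Reactants: 10 silylated aldol imide
Product: 11 (2S,3E)-4-Ar-2-[(R)-Ar(OTBS)methyl]but-3-en-1-ol
Conditions: LiBH4, MeOH (1 equiv), THF, 0 °C
Reagents that add atoms: none
Why: Reductive cleavage of the Evans auxiliary: LiBH4 with one equivalent of MeOH reduces the exocyclic imide carbonyl to the primary alcohol and releases 5 without forming an enolate, so C3 keeps its configuration (the descriptor changes from R to S only through the priority change) and the silyl ether, benzyl ethers and styrene are inert.

Step 6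
Reactants: 11 (2S,3E)-4-Ar-2-[(R)-Ar(OTBS)methyl]but-3-en-1-ol; 12 carbon monoxide
Product: 15 (3S,4S)-3-(4-benzyloxy-3-methoxybenzyl)-4-[(R)-Ar(OTBS)methyl]oxolan-2-ol (trans lactol; both anomers), via substrate phosphinite 13 (not isolated), via hydroxy aldehyde 14 (not isolated)
Conditions: Rh(acac)(CO)2 (3 mol %), Ph2POMe (15 mol %), CO/H2 (1:1, 40 bar), molecular sieves 4 Å, THF, 45 °C
Reagents that add atoms: carbon monoxide (compound 12), [C-]#[O+]
Why: Proposed new method: Ph2POMe swaps its methoxy group for the primary hydroxyl of 11 to give phosphinite 13, whose phosphorus holds a hydridocarbonyl complex of monovalent rhodium so that hydride goes to the benzylic carbon and rhodium to C4 inside a six-membered chelate (Rh, P, O, CH2, C3, C4); CO insertion with retention and hydrogenolysis of the acyl then give aldehyde 14 and free the phosphinite for the next turnover. The closest known reaction type is the branched-selective hydroformylation of homoallylic alcohols with a catalytic, reversibly bound phosphinite directing group, which has not been shown to override the benzylic preference of an aryl-substituted internal alkene. The one ring is closed by 5-exo-trig addition of the C3 hydroxymethyl oxygen to the new formyl carbon C5, giving the lactol. The new stereocenter C4 is controlled by the C3 stereocenter: in the chair-like chelate the large aryl(silyloxy)methyl group on C3 and the emerging arylmethyl group on C4 should both sit equatorial, which puts C5 trans to the C3 side chain, and because C4 is α to the masked aldehyde this trans isomer is also the thermodynamic one. The step needs formylation at C4 against the innate benzylic selectivity of a styrene and addition to one alkene face; the tether from the C3 CH2OH arm reaches C4 through a six-membered chelate but the benzylic carbon only through a seven-membered one, the electron-rich aryl group weakens the benzylic preference, and the equatorial preference of the C3 substituent selects the face.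

Step 7
Reactants: 15 trans lactol
Product: 16 (2S,3S)-2-(4-benzyloxy-3-methoxybenzyl)-3-[(R)-Ar(OTBS)methyl]butane-1,4-diol
Conditions: NaBH4, MeOH, 0 °C to rt
Reagents that add atoms: none
Why: Borohydride reduction of a lactol through its open hydroxy aldehyde form is fast and irreversible at 0 °C, so the diol should form without epimerisation at C4 and with the silyl ether intact; no stereocenter is formed.

Step 8
Reactants: 16 silyloxy diol
Product: 17 [(2R,3S,4S)-4-(4-benzyloxy-3-methoxybenzyl)-2-Ar-oxolan-3-yl]methanol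
Conditions: (1S)-(+)-camphor-10-sulfonic acid (0.2 equiv), CH2Cl2, 0 °C; aq. NaHCO3 quench
Reagents that add atoms: none
Why: Acid-catalysed SN1 etherification: protonation of the silyl ether lets the 4-alkoxybenzylic C2–O bond ionise, only the C5 hydroxyl can capture the cation through a five-membered transition state (the C3 arm would give an oxetane), and C2 is re-set under control of C3 with its aryl group trans to the C3 arm, because this avoids an all-cis 2,3,4-trisubstituted ring and is also the outcome of the reversible ionisation.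

Step 9
Reactants: 17 oxolane alcohol; 18 (R)-2-methylbutanoic acid
Product: 20 [(2R,3S,4S)-4-(4-benzyloxy-3-methoxybenzyl)-2-Ar-oxolan-3-yl]methyl (R)-2-methylbutanoate, via O-acylisourea 19 (not isolated)
Conditions: DCC, DMAP (0.1 equiv), CH2Cl2, 0 °C to rt
Reagents that add atoms: none
Why: Steglich esterification: DCC turns the acid into O-acylisourea 19 and DMAP transfers the acyl group to the only remaining hydroxyl under neutral conditions, which should leave the α-stereocenter of this simple α-alkyl acid intact.

Step 10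
Reactants: 20 dibenzyl ester
Product: 21 [(2R,3S,4S)-4-(4-hydroxy-3-methoxybenzyl)-2-(4-hydroxy-3-methoxyphenyl)oxolan-3-yl]methyl (R)-2-methylbutanoate (target)
Conditions: H2 (1 atm), Pd/C (10 wt %), EtOAc, rt
Reagents that add atoms: none
Why: Catalytic hydrogenolysis of the two aryl benzyl ethers over Pd/C in a neutral aprotic solvent is much faster than cleavage of the cyclic benzylic C2–O1 ether or reduction of the ester, so the bis-phenol should result with all four stereocenters unchanged.

Compound list
1 | 4-benzyloxy-3-methoxybenzaldehyde | COc1cc(C=O)ccc1OCc1ccccc1 | starting material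
2 | (2-carboxyethyl)triphenylphosphonium bromide | OC(=O)CC[P+](c1ccccc1)(c1ccccc1)c1ccccc1.[Br-] | starting material
3 | sodium 3-(triphenyl-λ5-phosphanylidene)propanoate (ylide carboxylate) | [Na+].[O-]C(=O)CC=P(c1ccccc1)(c1ccccc1)c1ccccc1 | intermediate
4 | (E)-4-(4-benzyloxy-3-methoxyphenyl)but-3-enoic acid | OC(=O)C/C=C/c1ccc(OCc2ccccc2)c(OC)c1 | intermediate
5 | (R)-4-benzyloxazolidin-2-one | O=C1N[C@H](Cc2ccccc2)CO1 | starting material
6 | (E)-4-(4-benzyloxy-3-methoxyphenyl)but-3-enoic 2,2-dimethylpropanoic anhydride | CC(C)(C)C(=O)OC(=O)C/C=C/c1ccc(OCc2ccccc2)c(OC)c1 | intermediate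
7 | (R)-4-benzyl-3-[(E)-4-(4-benzyloxy-3-methoxyphenyl)but-3-enoyl]oxazolidin-2-one | O=C(C/C=C/c1ccc(OCc2ccccc2)c(OC)c1)N1[C@H](Cc2ccccc2)COC1=O | intermediate
8 | (R)-4-benzyl-3-[(1Z,3E)-4-(4-benzyloxy-3-methoxyphenyl)-1-(dibutylboranyloxy)buta-1,3-dien-1-yl]oxazolidin-2-one | CCCCB(CCCC)O/C(=C\C=C\c1ccc(OCc2ccccc2)c(OC)c1)N1[C@H](Cc2ccccc2)COC1=O | intermediate
9 | (R)-4-benzyl-3-[(2R,3E)-4-(4-benzyloxy-3-methoxyphenyl)-2-[(R)-(4-benzyloxy-3-methoxyphenyl)(hydroxy)methyl]but-3-enoyl]oxazolidin-2-one | O=C([C@H](/C=C/c1ccc(OCc2ccccc2)c(OC)c1)[C@@H](O)c1ccc(OCc2ccccc2)c(OC)c1)N1[C@H](Cc2ccccc2)COC1=O | intermediate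
10 | (R)-4-benzyl-3-[(2R,3E)-4-(4-benzyloxy-3-methoxyphenyl)-2-[(R)-(4-benzyloxy-3-methoxyphenyl)(tert-butyldimethylsilyloxy)methyl]but-3-enoyl]oxazolidin-2-one | O=C([C@H](/C=C/c1ccc(OCc2ccccc2)c(OC)c1)[C@@H](O[Si](C)(C)C(C)(C)C)c1ccc(OCc2ccccc2)c(OC)c1)N1[C@H](Cc2ccccc2)COC1=O | intermediate
11 | (2S,3E)-4-(4-benzyloxy-3-methoxyphenyl)-2-[(R)-(4-benzyloxy-3-methoxyphenyl)(tert-butyldimethylsilyloxy)methyl]but-3-en-1-ol | OC[C@H](/C=C/c1ccc(OCc2ccccc2)c(OC)c1)[C@@H](O[Si](C)(C)C(C)(C)C)c1ccc(OCc2ccccc2)c(OC)c1 | intermediate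
12 | carbon monoxide | [C-]#[O+] | starting material
13 | (2S,3E)-4-(4-benzyloxy-3-methoxyphenyl)-2-[(R)-(4-benzyloxy-3-methoxyphenyl)(tert-butyldimethylsilyloxy)methyl]but-3-en-1-yl diphenylphosphinite | c1ccccc1P(c1ccccc1)OC[C@H](/C=C/c1ccc(OCc2ccccc2)c(OC)c1)[C@@H](O[Si](C)(C)C(C)(C)C)c1ccc(OCc2ccccc2)c(OC)c1 | intermediate
14 | (2S,3S,4R)-2-(4-benzyloxy-3-methoxybenzyl)-4-(4-benzyloxy-3-methoxyphenyl)-4-(tert-butyldimethylsilyloxy)-3-(hydroxymethyl)butanal | OC[C@@H]([C@@H](O[Si](C)(C)C(C)(C)C)c1ccc(OCc2ccccc2)c(OC)c1)[C@@H](C=O)Cc1ccc(OCc2ccccc2)c(OC)c1 | intermediate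
15 | (3S,4S)-3-(4-benzyloxy-3-methoxybenzyl)-4-[(R)-(4-benzyloxy-3-methoxyphenyl)(tert-butyldimethylsilyloxy)methyl]oxolan-2-ol, both anomers | OC1OC[C@@H]([C@@H](O[Si](C)(C)C(C)(C)C)c2ccc(OCc3ccccc3)c(OC)c2)[C@@H]1Cc1ccc(OCc2ccccc2)c(OC)c1 | intermediate
16 | (2S,3S)-2-(4-benzyloxy-3-methoxybenzyl)-3-[(R)-(4-benzyloxy-3-methoxyphenyl)(tert-butyldimethylsilyloxy)methyl]butane-1,4-diol | OC[C@@H]([C@@H](O[Si](C)(C)C(C)(C)C)c1ccc(OCc2ccccc2)c(OC)c1)[C@@H](CO)Cc1ccc(OCc2ccccc2)c(OC)c1 | intermediate
17 | [(2R,3S,4S)-4-(4-benzyloxy-3-methoxybenzyl)-2-(4-benzyloxy-3-methoxyphenyl)oxolan-3-yl]methanol | OC[C@@H]1[C@H](Cc2ccc(OCc3ccccc3)c(OC)c2)CO[C@H]1c1ccc(OCc2ccccc2)c(OC)c1 | intermediate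
18 | (R)-2-methylbutanoic acid | CC[C@@H](C)C(=O)O | starting material
19 | O-[(R)-2-methylbutanoyl]-N,N'-dicyclohexylisourea | CC[C@@H](C)C(=O)OC(=NC1CCCCC1)NC1CCCCC1 | intermediate
20 | [(2R,3S,4S)-4-(4-benzyloxy-3-methoxybenzyl)-2-(4-benzyloxy-3-methoxyphenyl)oxolan-3-yl]methyl (R)-2-methylbutanoate | CC[C@@H](C)C(=O)OC[C@@H]1[C@H](Cc2ccc(OCc3ccccc3)c(OC)c2)CO[C@H]1c1ccc(OCc2ccccc2)c(OC)c1 | intermediate
21 | [(2R,3S,4S)-4-(4-hydroxy-3-methoxybenzyl)-2-(4-hydroxy-3-methoxyphenyl)oxolan-3-yl]methyl (R)-2-methylbutanoate | CC[C@@H](C)C(=O)OC[C@@H]1[C@H](Cc2ccc(O)c(OC)c2)CO[C@H]1c1ccc(O)c(OC)c1 | target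

Total step count: 10. Longest linear sequence: 10 steps (from 1 and 2 to 21); 5, 12 and 18 enter as single reactants.

Steps most likely to fail

Step 6 (carries the label). What may go wrong: rhodium may be delivered to the benzylic carbon instead of C4 because the styrene preference outweighs the chelate. Hydride may also add to the wrong alkene face, or reversible β-hydride elimination towards C3 may move the double bond and erase the C3 center. The fallback uses known radical chemistry in place of the organometallic one-carbon delivery; it sets out from 11 and comes back at 16. The primary alcohol of 11 is treated with phosgene (toluene solution) and pyridine in THF at 0 °C to give the chloroformate F1, which is not isolated. Benzeneselenol and pyridine convert it into the Se-phenyl selenocarbonate F2. Slow addition of Bu3SnH with azobisisobutyronitrile in benzene at 80 °C should generate the alkoxycarbonyl radical, which closes 5-exo-trig onto C4 of the styrene; the resulting benzylic radical is reduced by the stannane, giving the trans lactone F3. The substituent on C3 should direct the ring closure trans as in other 5-exo radical cyclisations, and any cis lactone can be equilibrated with DBU, since C4 is α to the lactone carbonyl. LiBH4 in THF then reduces F3 to diol 16.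

Step 8. What may go wrong: the benzylic cation may be captured by the electron-rich arylmethyl ring on C4 (Friedel–Crafts closure to an aryltetralin), may lose the C3 proton, or may close on both faces. The fallback replaces SN1 at C2 by SN2 at C5 with the C2–O bond kept; it sets out from 16 and comes back at 20. MsCl and Et3N in CH2Cl2 at 0 °C give the bis-mesylate F4. Bu4NF in THF at 0 °C to rt removes the silyl group, and the freed C2 alkoxide displaces the C5 mesylate in a 5-exo-tet Williamson closure (attack on the C3 arm would need a four-membered ring). This gives the oxolane mesylate F5 with the C2 configuration of the syn aldol, which is the 2,3-trans arrangement of the target. The remaining primary mesylate is then displaced in DMF at 60 °C by cesium (R)-2-methylbutanoate F6, made in the flask from 18 and Cs2CO3, to give 20. This variant does rely on the C2 configuration set in step 3.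

Step 10. What may go wrong: hydrogenolysis may continue into the benzylic C2–O1 bond of the oxolane once the phenols are free, or stop at a mono-benzyl ether. The fallback debenzylates before the ring exists and then esterifies chemoselectively; it sets out from 16 and comes back at 21. Hydrogenolysis of 16 (H2, Pd/C, EtOAc), where the only benzylic C–O bond is a bulky silyl ether, should give the bis-phenol F7. The acid treatment of step 8 then closes it to (2R,3S,4S)-lariciresinol F8. A Mitsunobu esterification with 18 (PPh3, diisopropyl azodicarboxylate, THF, 0 °C) activates only the aliphatic primary alcohol and uses the carboxylic acid, the most acidic partner, as nucleophile, so the phenols should stay free and 21 should result directly.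

Further compounds
F1 | step 6 | (2S,3E)-4-(4-benzyloxy-3-methoxyphenyl)-2-[(R)-(4-benzyloxy-3-methoxyphenyl)(tert-butyldimethylsilyloxy)methyl]but-3-en-1-yl carbonochloridate | ClC(=O)OC[C@H](/C=C/c1ccc(OCc2ccccc2)c(OC)c1)[C@@H](O[Si](C)(C)C(C)(C)C)c1ccc(OCc2ccccc2)c(OC)c1
F2 | step 6 | O-[(2S,3E)-4-(4-benzyloxy-3-methoxyphenyl)-2-[(R)-(4-benzyloxy-3-methoxyphenyl)(tert-butyldimethylsilyloxy)methyl]but-3-en-1-yl] Se-phenyl carbonoselenoate | O=C(OC[C@H](/C=C/c1ccc(OCc2ccccc2)c(OC)c1)[C@@H](O[Si](C)(C)C(C)(C)C)c1ccc(OCc2ccccc2)c(OC)c1)[Se]c1ccccc1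
F3 | step 6 | (3S,4S)-3-(4-benzyloxy-3-methoxybenzyl)-4-[(R)-(4-benzyloxy-3-methoxyphenyl)(tert-butyldimethylsilyloxy)methyl]oxolan-2-one | O=C1OC[C@@H]([C@@H](O[Si](C)(C)C(C)(C)C)c2ccc(OCc3ccccc3)c(OC)c2)[C@@H]1Cc1ccc(OCc2ccccc2)c(OC)c1
F4 | step 8 | (2S,3S)-2-(4-benzyloxy-3-methoxybenzyl)-3-[(R)-(4-benzyloxy-3-methoxyphenyl)(tert-butyldimethylsilyloxy)methyl]butane-1,4-diyl dimethanesulfonate | CS(=O)(=O)OC[C@@H]([C@@H](O[Si](C)(C)C(C)(C)C)c1ccc(OCc2ccccc2)c(OC)c1)[C@@H](COS(C)(=O)=O)Cc1ccc(OCc2ccccc2)c(OC)c1
F5 | step 8 | [(2R,3S,4S)-4-(4-benzyloxy-3-methoxybenzyl)-2-(4-benzyloxy-3-methoxyphenyl)oxolan-3-yl]methyl methanesulfonate | CS(=O)(=O)OC[C@@H]1[C@H](Cc2ccc(OCc3ccccc3)c(OC)c2)CO[C@H]1c1ccc(OCc2ccccc2)c(OC)c1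
F6 | step 8 | cesium (R)-2-methylbutanoate | CC[C@@H](C)C(=O)[O-].[Cs+]
F7 | step 10 | (2S,3S)-2-(4-hydroxy-3-methoxybenzyl)-3-[(R)-(4-hydroxy-3-methoxyphenyl)(tert-butyldimethylsilyloxy)methyl]butane-1,4-diol | OC[C@@H]([C@@H](O[Si](C)(C)C(C)(C)C)c1ccc(O)c(OC)c1)[C@@H](CO)Cc1ccc(O)c(OC)c1
F8 | step 10 | 4-[(2R,3S,4S)-4-(4-hydroxy-3-methoxybenzyl)-3-(hydroxymethyl)oxolan-2-yl]-2-methoxyphenol, (2R,3S,4S)-lariciresinol | OC[C@@H]1[C@H](Cc2ccc(O)c(OC)c2)CO[C@H]1c1ccc(O)c(OC)c1
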